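**Retrosynthetic overview**

1. The depside ester bond (ring B carbonyl to O4 of ring A) is cut last. Ring B is a 4-O-benzyl-2-O-methyl benzoic acid, ring A the matching methyl ester with only O4 free, and both side-chain ketones are dioxolanes, so both rings come from one phenol.
2. The strategy rests on this feature: in ring A (and identically ring B) the 1,3-dioxygenated run C2(O)–C3–C4(O)–C5 is a four-carbon 1,1-dimethoxy-3-silyloxybutadiene unit, and C6–C1, carrying the 2-oxononyl chain and the ester, is a two-carbon alkynoate unit. A Diels–Alder benzannulation forms C1–C2 and C5–C6 and delivers O2 as a methyl ether and O4 as the only free phenol.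
3. The ynoate comes from methyl 3-oxodecanoate (ketal, aldehyde, alkyne, carboxylation); the diene comes from 1,1-dimethoxyethene and acetyl chloride.
4. Ring order: the benzene ring is built once (step 7) and used twice, rings A and B are joined in step 10, then ketal hydrolysis and BCl3 ether cleavage finish.

Key step: step 7

Remark: the target has no stereocentre, so no stereocontrol is needed; ring A is the methyl benzoate ring (C1 ester, C2 OH, C4 acyloxy, C6 2-oxononyl) and ring B the acyl ring.

**Route**

Step 1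
Reactants: 1 methyl 3-oxodecanoate
Product: 2 methyl 2-(2-heptyl-1,3-dioxolan-2-yl)acetate
Conditions: HOCH2CH2OH (2 equiv), TsOH·H2O (cat.), toluene, reflux, Dean–Stark
Reagents that add atoms: ethylene glycol, OCCO
Why: Acid-catalysed ketalisation with azeotropic removal of water converts the ketone of a beta-keto ester into its dioxolane while the ester is untouched, as for the ketals of acetoacetates.

Step 2
Reactants: 2 methyl 2-(2-heptyl-1,3-dioxolan-2-yl)acetate
Product: 4 2-(2-heptyl-1,3-dioxolan-2-yl)acetaldehyde, via aluminium hemiacetal 3 (not isolated)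
Conditions: i-Bu2AlH (1.1 equiv), CH2Cl2, −78 °C; MeOH, then aq. KNaC4H4O6
Reagents that add atoms: none
Why: Partial ester reduction with i-Bu2AlH at −78 °C should stop at the tetrahedral aluminium hemiacetal 3, which is stabilised by chelation to a dioxolane oxygen and releases the aldehyde only on work-up; the ketal is inert to hydride.

Step 3
Reactants: 4 2-(2-heptyl-1,3-dioxolan-2-yl)acetaldehyde
Product: 5 2-heptyl-2-(prop-2-yn-1-yl)-1,3-dioxolane
Conditions: MeC(O)C(N2)P(O)(OMe)2, K2CO3, MeOH, 0 °C to rt
Reagents that add atoms: dimethyl (1-diazo-2-oxopropyl)phosphonate, COP(=O)(OC)C(=[N+]=[N-])C(C)=O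
Why: Seyferth–Gilbert homologation in the Ohira–Bestmann version turns the aldehyde into the terminal alkyne under carbonate conditions that are too mild to eliminate the beta ketal oxygen.

Step 4
Reactants: 5 2-heptyl-2-(prop-2-yn-1-yl)-1,3-dioxolane; 6 methyl chloroformate
Product: 8 methyl 4-(2-heptyl-1,3-dioxolan-2-yl)but-2-ynoate, via lithium acetylide 7 (not isolated)
Conditions: n-BuLi (1.05 equiv), THF, −78 °C; then ClCO2Me, −78 to −20 °C; aq. NH4Cl
Reagents that add atoms: none
Why: Deprotonation of the terminal alkyne and C-acylation of the lithium acetylide by the chloroformate is the standard ynoate synthesis, and the low temperature with a buffered quench keeps the product from propargyl-to-allenyl isomerisation.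

Step 5
Reactants: 9 1,1-dimethoxyethene; 10 acetyl chloride
Product: 11 4,4-dimethoxybut-3-en-2-one
Conditions: Et3N, Et2O, 0 °C to rt
Reagents that add atoms: none
Why: The nucleophilic CH2 carbon of the ketene acetal is C-acylated by the acid chloride and the resulting dimethoxycarbenium ion loses a proton to the amine (acylation of ketene acetals), giving the push-pull enone.

Step 6
Reactants: 11 4,4-dimethoxybut-3-en-2-one
Product: 12 1,1-dimethoxy-3-(trimethylsilyloxy)buta-1,3-diene
Conditions: Me3SiCl, Et3N, ZnCl2 (cat.), toluene, 40 °C; filtration, distillation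
Reagents that add atoms: chlorotrimethylsilane, C[Si](C)(C)Cl
Why: Silyl enol ether formation under Danishefsky-type conditions can occur only towards the methyl group, the sole enolisable position, and so gives the cross-conjugated 2-silyloxydiene.

Step 7
Reactants: 12 1,1-dimethoxy-3-(trimethylsilyloxy)buta-1,3-diene; 8 methyl 4-(2-heptyl-1,3-dioxolan-2-yl)but-2-ynoate
Product: 15 methyl 6-[(2-heptyl-1,3-dioxolan-2-yl)methyl]-4-hydroxy-2-methoxybenzoate, via cycloadduct 13 (not isolated), via aryl silyl ether 14 (not isolated)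
Conditions: 12 (2 equiv), toluene, 110 °C, sealed tube; then MeOH, K2CO3 (cat.), rt
Reagents that add atoms: none
Why: Diene 12 (HOMO raised by three oxygen donors) and ynoate 8 (LUMO lowered by the ester) combine in a thermal, strongly asynchronous (4+2) cycloaddition that forms C5–C6 and C1–C2 of ring A and gives cyclohexa-1,4-diene 13; the closest known reaction type is the Diels–Alder benzannulation of 1,1-dialkoxy-3-silyloxybutadienes with alkynoates to 4-hydroxy-2-alkoxybenzoates. Ring A is closed by this intermolecular cycloaddition (a six-membered carbocycle from a four-carbon and a two-carbon unit, both new bonds made in one step), and 13 then aromatises by 1,4-elimination of methanol between the acetal carbon C2 and the C5 methylene to give silyl ether 14, which catalytic methanolysis converts into phenol 15. No stereocentre is created. The step needs regioselectivity: the CH2 terminus of the diene, the position of highest electron density because both the silyloxy group and the vinylogous ketene acetal push towards it, has to bond to the electrophilic beta carbon of the ynoate and the acetal carbon to the alpha carbon, and this matched polarisation places OMe on C2 next to the ester, the free hydroxyl on C4 and the side chain on C6. Chemoselectivity rests on the dioxolane, which blocks the isomerisation of a beta,gamma-alkynyl ketone to an allenone and withstands the neutral thermal stage and the basic methanolysis, and on the methyl ether formed at O2, which leaves O4 as the only phenol for the later acylation.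

Step 8
Reactants: 15 methyl 6-[(2-heptyl-1,3-dioxolan-2-yl)methyl]-4-hydroxy-2-methoxybenzoate
Product: 16 methyl 4-(benzyloxy)-6-[(2-heptyl-1,3-dioxolan-2-yl)methyl]-2-methoxybenzoate
Conditions: BnBr, K2CO3, DMF, rt
Reagents that add atoms: benzyl bromide, BrCc1ccccc1
Why: Williamson etherification of the single phenol proceeds under carbonate conditions that leave the ester and the ketal alone.

Step 9
Reactants: 16 methyl 4-(benzyloxy)-6-[(2-heptyl-1,3-dioxolan-2-yl)methyl]-2-methoxybenzoate
Product: 18 4-(benzyloxy)-6-[(2-heptyl-1,3-dioxolan-2-yl)methyl]-2-methoxybenzoic acid, via potassium carboxylate 17 (not isolated)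
Conditions: KOH (excess), DMSO/H2O (4:1), 90 °C; then cold aq. citric acid to pH 4
Reagents that add atoms: potassium hydroxide, [K+].[OH-]
Why: Saponification of the doubly ortho-substituted benzoate needs poorly solvated hydroxide in wet DMSO, conditions to which benzyl ether, methyl ether and ketal are stable; the cold, weakly acidic work-up spares the dioxolane and the acid is used at once.

Step 10
Reactants: 18 4-(benzyloxy)-6-[(2-heptyl-1,3-dioxolan-2-yl)methyl]-2-methoxybenzoic acid; 15 methyl 6-[(2-heptyl-1,3-dioxolan-2-yl)methyl]-4-hydroxy-2-methoxybenzoate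
Product: 20 methyl 4-({4-(benzyloxy)-6-[(2-heptyl-1,3-dioxolan-2-yl)methyl]-2-methoxybenzoyl}oxy)-6-[(2-heptyl-1,3-dioxolan-2-yl)methyl]-2-methoxybenzoate, via acid chloride 19 (not isolated)
Conditions: Me2C=C(Cl)NMe2 (1.2 equiv), CH2Cl2, 0 °C; then 15, Et3N, DMAP (cat.), 0 °C to rt
Reagents that add atoms: none
Why: The hindered acid is converted into its acid chloride under neutral conditions with the alpha-chloroenamine (Ghosez reagent), so the ketals never meet HCl, and DMAP-catalysed acylation then esterifies O4 of 15, the only free hydroxyl.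

Step 11
Reactants: 20 methyl 4-({4-(benzyloxy)-6-[(2-heptyl-1,3-dioxolan-2-yl)methyl]-2-methoxybenzoyl}oxy)-6-[(2-heptyl-1,3-dioxolan-2-yl)methyl]-2-methoxybenzoate
Product: 21 methyl 4-{[4-(benzyloxy)-2-methoxy-6-(2-oxononyl)benzoyl]oxy}-2-methoxy-6-(2-oxononyl)benzoate
Conditions: TsOH·H2O (cat.), acetone/H2O (10:1), rt
Reagents that add atoms: water, O
Why: Mild acid-catalysed ketal hydrolysis releases both ketones while the esters and the ethers are stable; it is placed before the BCl3 step so that the Lewis acid does not open the dioxolanes to oxocarbenium ions next to the esters.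

Step 12
Reactants: 21 methyl 4-{[4-(benzyloxy)-2-methoxy-6-(2-oxononyl)benzoyl]oxy}-2-methoxy-6-(2-oxononyl)benzoate
Product: 23 methyl 4-{[2,4-dihydroxy-6-(2-oxononyl)benzoyl]oxy}-2-hydroxy-6-(2-oxononyl)benzoate, via tris(dichloroboryl) ether 22 (not isolated)
Conditions: BCl3 (8 equiv), C6HMe5 (3 equiv), CH2Cl2, −78 to 0 °C; then ice-water
Reagents that add atoms: none
Why: BCl3 ether cleavage is chelation-directed: boron held between each ester carbonyl and its ortho methoxy oxygen lets chloride remove the methyl group, the benzyl ether is cleaved through a benzyl cation that pentamethylbenzene traps, and the esters and ketones should survive at this temperature before the aryloxyboranes are hydrolysed.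

**Compound list**

1 | methyl 3-oxodecanoate | CCCCCCCC(=O)CC(=O)OC | starting material
2 | methyl 2-(2-heptyl-1,3-dioxolan-2-yl)acetate | CCCCCCCC1(CC(=O)OC)OCCO1 | intermediate
3 | diisobutylaluminium 2-(2-heptyl-1,3-dioxolan-2-yl)-1-methoxyethoxide (aluminium hemiacetal, racemic, not isolated) | CCCCCCCC1(CC(OC)O[Al](CC(C)C)CC(C)C)OCCO1 | intermediate
4 | 2-(2-heptyl-1,3-dioxolan-2-yl)acetaldehyde | CCCCCCCC1(CC=O)OCCO1 | intermediate
5 | 2-heptyl-2-(prop-2-yn-1-yl)-1,3-dioxolane | CCCCCCCC1(CC#C)OCCO1 | intermediate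
6 | methyl chloroformate | COC(=O)Cl | starting material
7 | lithium acetylide of 5 (not isolated) | [Li]C#CCC1(CCCCCCC)OCCO1 | intermediate
8 | methyl 4-(2-heptyl-1,3-dioxolan-2-yl)but-2-ynoate | COC(=O)C#CCC1(CCCCCCC)OCCO1 | intermediate
9 | 1,1-dimethoxyethene | COC(=C)OC | starting material
10 | acetyl chloride | CC(Cl)=O | starting material
11 | 4,4-dimethoxybut-3-en-2-one | CC(=O)C=C(OC)OC | intermediate
12 | 1,1-dimethoxy-3-(trimethylsilyloxy)buta-1,3-diene | COC(OC)=CC(=C)O[Si](C)(C)C | intermediate
13 | methyl 2-[(2-heptyl-1,3-dioxolan-2-yl)methyl]-6,6-dimethoxy-4-(trimethylsilyloxy)cyclohexa-1,4-diene-1-carboxylate (cycloadduct, not isolated) | COC(=O)C1=C(CC2(CCCCCCC)OCCO2)CC(O[Si](C)(C)C)=CC1(OC)OC | intermediate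
14 | methyl 6-[(2-heptyl-1,3-dioxolan-2-yl)methyl]-2-methoxy-4-(trimethylsilyloxy)benzoate (aryl silyl ether, not isolated) | COC(=O)c1c(OC)cc(O[Si](C)(C)C)cc1CC2(CCCCCCC)OCCO2 | intermediate
15 | methyl 6-[(2-heptyl-1,3-dioxolan-2-yl)methyl]-4-hydroxy-2-methoxybenzoate | COC(=O)c1c(OC)cc(O)cc1CC2(CCCCCCC)OCCO2 | intermediate
16 | methyl 4-(benzyloxy)-6-[(2-heptyl-1,3-dioxolan-2-yl)methyl]-2-methoxybenzoate | COC(=O)c1c(OC)cc(OCc3ccccc3)cc1CC2(CCCCCCC)OCCO2 | intermediate
17 | potassium 4-(benzyloxy)-6-[(2-heptyl-1,3-dioxolan-2-yl)methyl]-2-methoxybenzoate (not isolated) | [K+].[O-]C(=O)c1c(OC)cc(OCc3ccccc3)cc1CC2(CCCCCCC)OCCO2 | intermediate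
18 | 4-(benzyloxy)-6-[(2-heptyl-1,3-dioxolan-2-yl)methyl]-2-methoxybenzoic acid | OC(=O)c1c(OC)cc(OCc3ccccc3)cc1CC2(CCCCCCC)OCCO2 | intermediate
19 | 4-(benzyloxy)-6-[(2-heptyl-1,3-dioxolan-2-yl)methyl]-2-methoxybenzoyl chloride (not isolated) | ClC(=O)c1c(OC)cc(OCc3ccccc3)cc1CC2(CCCCCCC)OCCO2 | intermediate
20 | methyl 4-({4-(benzyloxy)-6-[(2-heptyl-1,3-dioxolan-2-yl)methyl]-2-methoxybenzoyl}oxy)-6-[(2-heptyl-1,3-dioxolan-2-yl)methyl]-2-methoxybenzoate | COC(=O)c1c(OC)cc(OC(=O)c3c(OC)cc(OCc5ccccc5)cc3CC4(CCCCCCC)OCCO4)cc1CC2(CCCCCCC)OCCO2 | intermediate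
21 | methyl 4-{[4-(benzyloxy)-2-methoxy-6-(2-oxononyl)benzoyl]oxy}-2-methoxy-6-(2-oxononyl)benzoate | COC(=O)c1c(OC)cc(OC(=O)c2c(OC)cc(OCc3ccccc3)cc2CC(=O)CCCCCCC)cc1CC(=O)CCCCCCC | intermediate
22 | methyl 4-{[2,4-bis(dichloroboryloxy)-6-(2-oxononyl)benzoyl]oxy}-2-(dichloroboryloxy)-6-(2-oxononyl)benzoate (not isolated) | CCCCCCCC(=O)Cc1cc(OC(=O)c2c(OB(Cl)Cl)cc(OB(Cl)Cl)cc2CC(=O)CCCCCCC)cc(OB(Cl)Cl)c1C(=O)OC | intermediate
23 | methyl 4-{[2,4-dihydroxy-6-(2-oxononyl)benzoyl]oxy}-2-hydroxy-6-(2-oxononyl)benzoate (CNP0110390.0) | CCCCCCCC(=O)Cc1cc(OC(=O)c2c(O)cc(O)cc2CC(=O)CCCCCCC)cc(O)c1C(=O)OC | target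

**Step count and risks**

Total step count: 12. Longest linear sequence: 10 steps (steps 1–4 and 7–12); steps 5 and 6 form the diene branch.

Steps most likely to fail:

Step 7. The cycloaddition may be slow, because the beta carbon of 8 carries a neopentyl-type CH2–C(ketal) group, and on long heating the diene may desilylate or oligomerise before it adds, or add in a stepwise Michael fashion without ring closure. The fallback sets out from 2 and returns at 14 and 15, replacing the ynoate by a more reactive allenoate dienophile. Ester 2 is saponified (LiOH, THF/H2O) to 2-(2-heptyl-1,3-dioxolan-2-yl)acetic acid F1, which the alpha-chloroenamine of step 10 converts into 2-(2-heptyl-1,3-dioxolan-2-yl)acetyl chloride F2. Et3N in CH2Cl2 at 0 °C dehydrochlorinates F2 to (2-heptyl-1,3-dioxolan-2-yl)ketene F3, and Wittig olefination of the ketene carbonyl by Ph3P=CHCO2Me present in the flask should give methyl 4-(2-heptyl-1,3-dioxolan-2-yl)buta-2,3-dienoate F4. Diene 12 should add across the ester-conjugated double bond of F4 at 60–80 °C in toluene with the same polarity matching (diene CH2 to the central allene carbon), giving methyl 2-[(2-heptyl-1,3-dioxolan-2-yl)methylidene]-6,6-dimethoxy-4-(trimethylsilyloxy)cyclohex-4-ene-1-carboxylate F5. Loss of methanol and migration of the exocyclic double bond into the ring then lead to silyl ether 14, which is methanolysed as in step 7 to 15.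

Step 11. Under Brønsted acid the liberated ring B ketone may enolise and its enol oxygen may attack the neighbouring aryl ester (enol-lactonisation to an isocoumarin), which would break the depside bond; the second ketal may also hydrolyse slowly. The fallback sets out from 20 and returns at 23 without any new isolated compound. Compound 20 is treated directly with BCl3 and pentamethylbenzene (CH2Cl2, −78 to 0 °C), which opens both dioxolanes by Lewis-acid ketal cleavage in the same operation that removes the benzyl and methyl ethers. The ester carbonyls are tied up as boron chelates during this time and the ketones appear only on the cold aqueous quench, which gives 23.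

Step 12. BCl3 may also attack the depside or methyl ester, trigger lactonisation of the boron-complexed ketones, stop at partial demethylation, or allow benzylation of the electron-rich rings by the liberated benzyl cation. The fallback sets out from 15 and returns at 23; it removes the methyl ethers before the depside bond exists and ends with a neutral hydrogenolysis.
- Phenol 15 is treated with BCl3 (CH2Cl2, −78 to 0 °C, aqueous work-up), which cleaves the ortho methyl ether and the dioxolane and should give methyl 2,4-dihydroxy-6-(2-oxononyl)benzoate F6.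
- Re-ketalisation (ethylene glycol, HC(OMe)3, TsOH cat., rt) gives methyl 6-[(2-heptyl-1,3-dioxolan-2-yl)methyl]-2,4-dihydroxybenzoate F7.
- One portion of F7 is dibenzylated (BnBr, K2CO3, DMF, 60 °C) to methyl 2,4-bis(benzyloxy)-6-[(2-heptyl-1,3-dioxolan-2-yl)methyl]benzoate F8 and saponified as in step 9 to 2,4-bis(benzyloxy)-6-[(2-heptyl-1,3-dioxolan-2-yl)methyl]benzoic acid F9.
- The acid is activated as in step 10 to 2,4-bis(benzyloxy)-6-[(2-heptyl-1,3-dioxolan-2-yl)methyl]benzoyl chloride F10. This acylates the 4-hydroxyl of a second portion of F7 (the 2-hydroxyl is hydrogen-bonded to the ester and far less reactive) to give methyl 4-({2,4-bis(benzyloxy)-6-[(2-heptyl-1,3-dioxolan-2-yl)methyl]benzoyl}oxy)-6-[(2-heptyl-1,3-dioxolan-2-yl)methyl]-2-hydroxybenzoate F11.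
- Ketal hydrolysis as in step 11 gives methyl 4-{[2,4-bis(benzyloxy)-6-(2-oxononyl)benzoyl]oxy}-2-hydroxy-6-(2-oxononyl)benzoate F12, and hydrogenolysis (H2, Pd/C, EtOAc, rt) removes both benzyl ethers to give 23.

**Further compounds**

F1 | step 7 | 2-(2-heptyl-1,3-dioxolan-2-yl)acetic acid | CCCCCCCC1(CC(=O)O)OCCO1
F2 | step 7 | 2-(2-heptyl-1,3-dioxolan-2-yl)acetyl chloride | CCCCCCCC1(CC(=O)Cl)OCCO1
F3 | step 7 | (2-heptyl-1,3-dioxolan-2-yl)ketene | CCCCCCCC1(C=C=O)OCCO1
F4 | step 7 | methyl 4-(2-heptyl-1,3-dioxolan-2-yl)buta-2,3-dienoate (racemic) | COC(=O)C=C=CC1(CCCCCCC)OCCO1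
F5 | step 7 | methyl 2-[(2-heptyl-1,3-dioxolan-2-yl)methylidene]-6,6-dimethoxy-4-(trimethylsilyloxy)cyclohex-4-ene-1-carboxylate (isomer mixture) | COC(=O)C1C(=CC2(CCCCCCC)OCCO2)CC(O[Si](C)(C)C)=CC1(OC)OC
F0 | step 11 | none | none
F6 | step 12 | methyl 2,4-dihydroxy-6-(2-oxononyl)benzoate | COC(=O)c1c(O)cc(O)cc1CC(=O)CCCCCCC
F7 | step 12 | methyl 6-[(2-heptyl-1,3-dioxolan-2-yl)methyl]-2,4-dihydroxybenzoate | COC(=O)c1c(O)cc(O)cc1CC2(CCCCCCC)OCCO2
F8 | step 12 | methyl 2,4-bis(benzyloxy)-6-[(2-heptyl-1,3-dioxolan-2-yl)methyl]benzoate | COC(=O)c1c(OCc3ccccc3)cc(OCc4ccccc4)cc1CC2(CCCCCCC)OCCO2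
F9 | step 12 | 2,4-bis(benzyloxy)-6-[(2-heptyl-1,3-dioxolan-2-yl)methyl]benzoic acid | OC(=O)c1c(OCc3ccccc3)cc(OCc4ccccc4)cc1CC2(CCCCCCC)OCCO2
F10 | step 12 | 2,4-bis(benzyloxy)-6-[(2-heptyl-1,3-dioxolan-2-yl)methyl]benzoyl chloride | ClC(=O)c1c(OCc3ccccc3)cc(OCc4ccccc4)cc1CC2(CCCCCCC)OCCO2
F11 | step 12 | methyl 4-({2,4-bis(benzyloxy)-6-[(2-heptyl-1,3-dioxolan-2-yl)methyl]benzoyl}oxy)-6-[(2-heptyl-1,3-dioxolan-2-yl)methyl]-2-hydroxybenzoate | COC(=O)c1c(O)cc(OC(=O)c3c(OCc5ccccc5)cc(OCc6ccccc6)cc3CC4(CCCCCCC)OCCO4)cc1CC2(CCCCCCC)OCCO2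
F12 | step 12 | methyl 4-{[2,4-bis(benzyloxy)-6-(2-oxononyl)benzoyl]oxy}-2-hydroxy-6-(2-oxononyl)benzoate | COC(=O)c1c(O)cc(OC(=O)c2c(OCc3ccccc3)cc(OCc4ccccc4)cc2CC(=O)CCCCCCC)cc1CC(=O)CCCCCCC
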